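**Conventions and assumptions**
- Labels C1–C20 are the ent-kaurane positions of the target and are used only to locate atoms.
- The (−)-menthyl fumarate auxiliary is taken to give (S,S) Diels–Alder adducts, so the (+)-menthyl ester is used. If the sense is the opposite, swap the menthol enantiomer.
- In step 21 the cinchona pseudo-enantiomer that delivers (S)-26 is used.

**Retrosynthetic overview**
1. Exo-methylene enone from ketone 35 by Mannich methylenation; ring D from a Dieckmann closure (C16 onto the C8 ester, 33 → 34).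
2. Ring C from a C9–C11 nitro-Michael union of west lactone 17 with east nitro ester 29, then C8–C14 alkylation; C11–OH by Nef then L-Selectride.
3. Key ring closure: spiro δ-lactone (ring B) of 17 by intramolecular Knoevenagel–aldol condensation of malonate aldehyde 16.
4. West: ring A by auxiliary-controlled [4+2] (2 + 5), C4 by aldol–lactonization, C10 by ester-enolate alkylation. East: cinchona desymmetrization of anhydride 25.
5. Ring order: A → THF acetal → B (lactone) → C → D.

## West fragment

**Step 1**
Reactants: 1 ethyl vinyl ketone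
Product: 2 (Z)-3-(tert-butyldimethylsilyloxy)penta-1,3-diene
Conditions: TBSOTf, Et3N, Et2O, 0 °C
Reagents that add atoms: TBSOTf, CC(C)(C)[Si](C)(C)OS(=O)(=O)C(F)(F)F
Why: Soft enolization gives the cross-conjugated silyl dienol ether, with the methyl cis to OSi and therefore "outside" in the s-cis diene.

**Step 2**
Reactants: 3 (+)-menthol (2 equiv); 4 fumaryl chloride
Product: 5 di-(+)-menthyl fumarate
Conditions: pyridine, DMAP (cat.), CH2Cl2, 0 °C → rt
Reagents that add atoms: none
Why: Simple double O-acylation installs the C2-symmetric chiral auxiliary pair.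

**Step 3**
Reactants: 2; 5
Product: 6 di-(+)-menthyl (1R,2R)-3-methyl-4-oxocyclohexane-1,2-dicarboxylate (trans diester, C3-methyl epimers)
Conditions: Et2AlCl, toluene, −78 → −40 °C; then 1 M HCl, THF, 0 °C
Reagents that add atoms: none
Why: Lewis-acid-promoted asymmetric Diels–Alder (or Mukaiyama–Michael/Michael) on the chiral fumarate; the menthyl groups shield one face and fix C5 (R), and acid unveils the C3 ketone.

**Step 4**
Reactants: 6
Product: 7 cis-fused keto γ-lactone, (+)-menthyl (3aR,7R,7aS)-3a-methyl-1,4-dioxooctahydro-2-benzofuran-7-carboxylate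
Conditions: 37% aq. HCHO (1.5 equiv), DBU (0.2 equiv), THF, rt; then TsOH (cat.), toluene, 60 °C
Reagents that add atoms: formaldehyde, C=O
Why: Reversible crossed aldol at the methyl-bearing α-carbon; only the adduct with CH2OH cis to the C5 ester is drained as the cis-fused lactone, which sets quaternary C4 with C19 cis to C6.

**Step 5**
Reactants: 7
Product: 8 C3 1,3-dithiolane of 7
Conditions: HSCH2CH2SH, BF3·OEt2, CH2Cl2, 0 °C → rt
Reagents that add atoms: ethane-1,2-dithiol, SCCS
Why: Dithioketalization of the only ketone; lactone and ester are inert.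

**Step 6**
Reactants: 8
Product: 9 (+)-menthyl (3aR,7R,7aS)-3a-methyl-1-oxooctahydro-2-benzofuran-7-carboxylate
Conditions: Raney Ni (W-2), EtOH, reflux
Reagents that add atoms: none
Why: Mozingo desulfurization removes the C3 oxygen once it has activated C4.

**Step 7**
Reactants: 9
Product: 10 lactol (C6 hemiacetal, anomers)
Conditions: DIBAL-H (1.1 equiv), CH2Cl2, −78 °C
Reagents that add atoms: none
Why: The γ-lactone is reduced to the lactol much faster than the hindered secondary menthyl ester.

**Step 8**
Reactants: 10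
Product: 11 methyl acetal (C19–O–C6(OMe) ring, OMe trans to the C5–C10 bond; C10 still CH–CO2Men)
Conditions: MeOH, HC(OMe)3, PPTS, rt
Reagents that add atoms: methanol, CO
Why: Fischer-type acetalization via the oxocarbenium ion gives the thermodynamic exo anomer, which is the 6S configuration of the target.

**Step 9**
Reactants: 11
Product: 12 C10-quaternary ester (β-CH2OBn = C9, α-CO2Men = C20)
Conditions: LDA, THF/HMPA, −78 °C; BnOCH2Cl, −78 → −20 °C
Reagents that add atoms: benzyl chloromethyl ether, ClCOCc1ccccc1
Why: Ester-enolate alkylation; the electrophile enters equatorially on the β face, anti to the axial C19–O bridge and the acetal ring, so C20 ends cis to C6 and C19.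

**Step 10**
Reactants: 12
Product: 13 neopentyl alcohol (C20–OH; C9 as CH2OBn)
Conditions: LiAlH4, THF, 0 °C → reflux
Reagents that add atoms: none
Why: Hydride reduction of the hindered ester (menthol recovered); the acetal and benzyl ether are stable.

**Step 11**
Reactants: 13
Product: 14 mixed methyl malonate of the C20 alcohol
Conditions: methyl malonyl chloride, pyridine, CH2Cl2, 0 °C
Reagents that add atoms: methyl 3-chloro-3-oxopropanoate, COC(=O)CC(=O)Cl
Why: O-acylation brings in C7, C8 and C15.

**Step 12**
Reactants: 14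
Product: 15 C9 primary alcohol
Conditions: H2 (1 atm), Pd/C, EtOAc, rt (used at once)
Reagents that add atoms: none
Why: Neutral hydrogenolysis of the benzyl ether; neutral conditions and immediate use suppress 1,3-acyl migration.

**Step 13**
Reactants: 15
Product: 16 C9 aldehyde
Conditions: Dess–Martin periodinane, NaHCO3, CH2Cl2, 0 °C → rt
Reagents that add atoms: none
Why: Mild oxidation to a non-enolizable neopentyl aldehyde.

**Step 14 (key ring closure)**
Reactants: 16
Product: 17 spiro α-methoxycarbonyl-α,β-unsaturated δ-lactone (C8=C9)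
Conditions: piperidine (cat.), AcOH (cat.), benzene, 4 Å MS, rt → 40 °C
Reagents that add atoms: none
Why: Intramolecular Knoevenagel (aldol addition then E1cB dehydration) of the malonate onto the tethered aldehyde closes the six-membered lactone and creates a doubly activated acceptor at C9.

## East fragment

**Step 15**
Reactants: 18 dimethyl malonate; 19 cis-1,4-dichlorobut-2-ene
Product: 20 dimethyl cyclopent-3-ene-1,1-dicarboxylate
Conditions: LiH, DMF, 0 °C → rt
Reagents that add atoms: none
Why: Double malonate alkylation (SN2 then 5-exo-tet).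

**Step 16**
Reactants: 20
Product: 21 methyl cyclopent-3-ene-1-carboxylate
Conditions: LiCl, H2O, DMSO, 160 °C
Reagents that add atoms: none
Why: Krapcho dealkoxycarbonylation of a geminal diester.

**Step 17**
Reactants: 21
Product: 22 cyclopent-3-en-1-ylmethanol
Conditions: LiAlH4, Et2O, 0 °C
Reagents that add atoms: none
Why: Ester reduction.

**Step 18**
Reactants: 22
Product: 23 4-(chloromethyl)cyclopent-1-ene
Conditions: PPh3, CCl4, CH2Cl2, rt → 40 °C
Reagents that add atoms: carbon tetrachloride, ClC(Cl)(Cl)Cl
Why: Appel chlorination of a primary alcohol.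

**Step 19**
Reactants: 23
Product: 24 3-(chloromethyl)pentanedioic acid
Conditions: RuCl3·xH2O (cat.), NaIO4, CCl4/MeCN/H2O, rt
Reagents that add atoms: sodium periodate, [Na+].[O-]I(=O)(=O)=O; water, O
Why: RuO4 oxidative cleavage of the ring alkene to the prochiral diacid.

**Step 20**
Reactants: 24
Product: 25 3-(chloromethyl)glutaric anhydride
Conditions: Ac2O, reflux; evaporate
Reagents that add atoms: none
Why: Cyclodehydration to the prochiral six-membered anhydride.

**Step 21**
Reactants: 25
Product: 26 (S)-3-(chloromethyl)-5-methoxy-5-oxopentanoic acid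
Conditions: MeOH (10 equiv), (DHQD)2AQN or (DHQ)2AQN (20 mol %), Et2O, −40 °C
Reagents that add atoms: methanol, CO
Why: Cinchona-catalyzed desymmetrizing alcoholysis of the prochiral anhydride sets the future C13 stereocenter.

**Step 22**
Reactants: 26
Product: 27 methyl (S)-3-(chloromethyl)-5-hydroxypentanoate (used crude to avoid δ-lactonization)
Conditions: BH3·SMe2, THF, −10 → 0 °C
Reagents that add atoms: none
Why: Borane reduces the carboxylic acid chemoselectively in the presence of the methyl ester.

**Step 23**
Reactants: 27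
Product: 28 methyl (R)-3-(chloromethyl)-5-iodopentanoate
Conditions: I2, PPh3, imidazole, CH2Cl2, 0 °C
Reagents that add atoms: iodine, II
Why: Appel-type iodination of the primary alcohol; the descriptor changes only because CIP priorities change.

**Step 24**
Reactants: 28
Product: 29 methyl (S)-3-(chloromethyl)-5-nitropentanoate
Conditions: NaNO2, phloroglucinol, DMSO, rt
Reagents that add atoms: sodium nitrite, [Na+].[O-]N=O
Why: Kornblum displacement occurs at the primary iodide only; the β-branched chloride is inert.

## Union and endgame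

**Step 25**
Reactants: 17; 29
Product: 30 Michael adduct (C9–C11 bond; C9 as in target; C8 and C11 epimer mixtures)
Conditions: DBU (1.1 equiv), MeCN, 0 °C → rt; NH4Cl quench
Reagents that add atoms: none
Why: Nitro-Michael addition to the alkylidene malonate; the nitronate attacks C9 on the lactone face next to C1, anti to the C5 branch carrying the acetal ring, which sets C9.

**Step 26**
Reactants: 30
Product: 31 ring-C nitro bicycle (C8 quaternary, C8–C14 bond; C11 epimers; major C8 epimer drawn)
Conditions: Cs2CO3, NaI, DMF, 60 °C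
Reagents that add atoms: none
Why: The malonate-type C8 enolate, more acidic than the nitroalkane, closes ring C by 6-exo-tet C-alkylation (Michael-initiated ring closure); either C8 epimer converges in step 29.

**Step 27**
Reactants: 31
Product: 32 C11 ketone
Conditions: KOtBu, THF, −78 °C; then O3, CH2Cl2/MeOH, −78 °C; Me2S
Reagents that add atoms: ozone, [O-][O+]=O
Why: Oxidative Nef reaction (ozonolysis of the nitronate) gives the ketone without prolonged base contact at the epimerizable C9.

**Step 28**
Reactants: 32
Product: 33 C11 triethylsilyl ether (11-O on the face of C10, as in target)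
Conditions: L-Selectride, THF, −78 °C; then TESOTf, 2,6-lutidine, −78 → 0 °C
Reagents that add atoms: triethylsilyl triflate, CC[Si](CC)(CC)OS(=O)(=O)C(F)(F)F
Why: With C10 equatorial on ring C, the bulky hydride attacks equatorially, away from the axial C8 acyl group, giving the axial alkoxide, which is silylated in situ before it can lactonize onto C7.

**Step 29**
Reactants: 33
Product: 34 bicyclo[3.2.1]octane β-keto ester (ring D; C15 ketone, C16–CO2Me)
Conditions: LiHMDS (2.5 equiv), THF, −78 °C → rt; AcOH quench
Reagents that add atoms: none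
Why: Dieckmann condensation; only the C8 carbonyl cis to the C13 arm can be reached, so C13 (from 29) dictates C8, and if the lactone carbonyl is the one attacked, the freed C20 alkoxide re-lactonizes onto the other ester to give the same product.

**Step 30**
Reactants: 34
Product: 35 C15 ketone with C16 as CH2
Conditions: LiCl, H2O, DMSO, 120 °C
Reagents that add atoms: none
Why: Krapcho demethoxycarbonylation of the β-keto ester; the lactone and acetal are stable to neutral halide.

**Step 31**
Reactants: 35
Product: 36 α-methylene cyclopentanone (11-OTES)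
Conditions: LiHMDS, THF, −78 °C; Me2N=CH2+ I−; then MeI; then aq. NaHCO3
Reagents that add atoms: Eschenmoser's salt, C=[N+](C)C.[I-]
Why: Mannich reaction at C16, the only enolizable position, followed by quaternization and elimination installs C17.

**Step 32**
Reactants: 36
Product: 37 angustifolin
Conditions: PPTS, MeOH, rt
Reagents that add atoms: none (MeOH only exchanges the acetal OMe)
Why: Mild acid methanolysis removes the TES ether and re-equilibrates the C6 methyl acetal to the thermodynamic 6S anomer.

## Compound list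

1 | ethyl vinyl ketone | C=CC(=O)CC | starting material
2 | (Z)-3-(tert-butyldimethylsilyloxy)penta-1,3-diene | C=C/C(=C/C)O[Si](C)(C)C(C)(C)C | intermediate
3 | (+)-menthol (1S,2R,5S) | O[C@H]1C[C@@H](C)CC[C@@H]1C(C)C | starting material
4 | fumaryl chloride | O=C(Cl)/C=C/C(Cl)=O | starting material
5 | di-(+)-menthyl fumarate | O=C(/C=C/C(=O)O[C@H]1C[C@@H](C)CC[C@@H]1C(C)C)O[C@H]1C[C@@H](C)CC[C@@H]1C(C)C | intermediate
6 | di-(+)-menthyl (1R,2R)-3-methyl-4-oxocyclohexane-1,2-dicarboxylate (C3 epimers) | O=C(O[C@H]1C[C@@H](C)CC[C@@H]1C(C)C)[C@@H]2CCC(=O)C(C)[C@H]2C(=O)O[C@H]3C[C@@H](C)CC[C@@H]3C(C)C | intermediate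
7 | (+)-menthyl (3aR,7R,7aS)-3a-methyl-1,4-dioxooctahydro-2-benzofuran-7-carboxylate | O=C(O[C@H]3C[C@@H](C)CC[C@@H]3C(C)C)[C@@H]1CCC(=O)[C@@]2(C)COC(=O)[C@H]21 | intermediate
8 | 4-spiro-1,3-dithiolane of 7 | O=C(O[C@H]4C[C@@H](C)CC[C@@H]4C(C)C)[C@@H]1CCC2(SCCS2)[C@@]3(C)COC(=O)[C@H]31 | intermediate
9 | (+)-menthyl (3aR,7R,7aS)-3a-methyl-1-oxooctahydro-2-benzofuran-7-carboxylate | O=C(O[C@H]3C[C@@H](C)CC[C@@H]3C(C)C)[C@@H]1CCC[C@@]2(C)COC(=O)[C@H]21 | intermediate
10 | lactol of 9 (C6–OH, anomers) | O=C(O[C@H]3C[C@@H](C)CC[C@@H]3C(C)C)[C@@H]1CCC[C@@]2(C)COC(O)[C@H]21 | intermediate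
11 | methyl acetal ester (OMe exo) | O=C(O[C@H]3C[C@@H](C)CC[C@@H]3C(C)C)[C@@H]1CCC[C@@]2(C)CO[C@H](OC)[C@H]21 | intermediate
12 | C10-quaternary ester (β-CH2OBn, α-CO2-menthyl) | c1ccccc1COC[C@@]1(CCC[C@@]2(C)CO[C@H](OC)[C@H]21)C(=O)O[C@H]1C[C@@H](C)CC[C@@H]1C(C)C | intermediate
13 | C20 alcohol, C9 benzyl ether | c1ccccc1COC[C@@]1(CCC[C@@]2(C)CO[C@H](OC)[C@H]21)CO | intermediate
14 | C20 methyl malonate, C9 benzyl ether | c1ccccc1COC[C@@]1(CCC[C@@]2(C)CO[C@H](OC)[C@H]21)COC(=O)CC(=O)OC | intermediate
15 | C20 methyl malonate, C9 alcohol | OC[C@@]1(CCC[C@@]2(C)CO[C@H](OC)[C@H]21)COC(=O)CC(=O)OC | intermediate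
16 | C20 methyl malonate, C9 aldehyde | O=C[C@@]1(CCC[C@@]2(C)CO[C@H](OC)[C@H]21)COC(=O)CC(=O)OC | intermediate
17 | spiro 3-methoxycarbonyl-5,6-dihydropyran-2-one (west fragment) | COC(=O)C1=C[C@@]2(CCC[C@@]3(C)CO[C@H](OC)[C@H]32)COC1=O | intermediate
18 | dimethyl malonate | COC(=O)CC(=O)OC | starting material
19 | cis-1,4-dichlorobut-2-ene | ClC/C=C\CCl | starting material
20 | dimethyl cyclopent-3-ene-1,1-dicarboxylate | COC(=O)C1(C(=O)OC)CC=CC1 | intermediate
21 | methyl cyclopent-3-ene-1-carboxylate | COC(=O)C1CC=CC1 | intermediate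
22 | cyclopent-3-en-1-ylmethanol | OCC1CC=CC1 | intermediate
23 | 4-(chloromethyl)cyclopent-1-ene | ClCC1CC=CC1 | intermediate
24 | 3-(chloromethyl)pentanedioic acid | OC(=O)CC(CCl)CC(=O)O | intermediate
25 | 3-(chloromethyl)glutaric anhydride | O=C1CC(CCl)CC(=O)O1 | intermediate
26 | (S)-3-(chloromethyl)-5-methoxy-5-oxopentanoic acid | OC(=O)C[C@H](CCl)CC(=O)OC | intermediate
27 | methyl (S)-3-(chloromethyl)-5-hydroxypentanoate | OCC[C@H](CCl)CC(=O)OC | intermediate
28 | methyl (R)-3-(chloromethyl)-5-iodopentanoate | ICC[C@H](CCl)CC(=O)OC | intermediate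
29 | methyl (S)-3-(chloromethyl)-5-nitropentanoate (east fragment) | [O-][N+](=O)CC[C@H](CCl)CC(=O)OC | intermediate
30 | Michael adduct (C8, C11 epimers) | ClC[C@H](CC(=O)OC)CC([N+](=O)[O-])[C@H]1[C@@]2(CCC[C@@]3(C)CO[C@H](OC)[C@H]32)COC(=O)C1C(=O)OC | intermediate
31 | ring-C nitro compound (C11 epimers; major C8 epimer) | COC(=O)[C@]12C[C@H](CC(=O)OC)CC([N+](=O)[O-])[C@H]1[C@@]3(CCC[C@@]4(C)CO[C@H](OC)[C@H]43)COC2=O | intermediate
32 | C11 ketone | COC(=O)[C@]12C[C@H](CC(=O)OC)CC(=O)[C@H]1[C@@]3(CCC[C@@]4(C)CO[C@H](OC)[C@H]43)COC2=O | intermediate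
33 | C11 TES ether | COC(=O)[C@]12C[C@H](CC(=O)OC)C[C@@H](O[Si](CC)(CC)CC)[C@H]1[C@@]3(CCC[C@@]4(C)CO[C@H](OC)[C@H]43)COC2=O | intermediate
34 | bicyclo[3.2.1] β-keto ester (C16 epimers/enol) | COC(=O)C1C(=O)[C@]23C[C@H]1C[C@@H](O[Si](CC)(CC)CC)[C@H]2[C@@]1(CCC[C@@]2(C)CO[C@H](OC)[C@H]21)COC3=O | intermediate
35 | C15 ketone, 11-OTES | C1C(=O)[C@]23C[C@H]1C[C@@H](O[Si](CC)(CC)CC)[C@H]2[C@@]1(CCC[C@@]2(C)CO[C@H](OC)[C@H]21)COC3=O | intermediate
36 | 11-O-TES angustifolin | C=C1C(=O)[C@]23C[C@H]1C[C@@H](O[Si](CC)(CC)CC)[C@H]2[C@@]1(CCC[C@@]2(C)CO[C@H](OC)[C@H]21)COC3=O | intermediate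
37 | angustifolin | C=C1C(=O)[C@]23C[C@H]1C[C@@H](O)[C@H]2[C@@]1(CCC[C@@]2(C)CO[C@H](OC)[C@H]21)COC3=O | target

## Summary

- **Total steps:** 32 (west 14, east 10, union and endgame 8).
- **Longest linear sequence:** 21 steps (1, 3–14, 25–32), which is 66% of the total.

**Three steps most likely to fail**

1. **Steps 25–26 (nitro-Michael at the neopentyl C9, then ring-C alkylation).** Retro-Michael and nitronate O-alkylation can compete on heating. Fallback: add nitroethane to 17 instead, C-alkylate C8 with methyl (E)-4-bromocrotonate, run the Nef reaction, and close ring C by intramolecular Michael addition of the C11 methyl-ketone enolate onto the enoate (C12 → C13). This also delivers the CH2CO2Me arm.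

2. **Step 29 (Dieckmann).** It must go through the strained ring-C conformer with C10 axial and attacks an ester on a quaternary carbon. Fallback: remove the C8 ester (Krapcho), convert the arm ester to the aldehyde, and close ring D by intramolecular aldol of the lactone enolate (C8 → C15), then oxidize C15–OH to the ketone.

3. **Step 28 (C11 configuration and competing γ-lactonization onto C7).** The facial argument is conformational and unverified. Fallback: carry the C11 ketone (as its dioxolane) through ring-D formation and set C11–OH at the end on the rigid bicyclo[3.2.1] core, where the target's equatorial alcohol is the thermodynamic one (Meerwein–Ponndorf–Verley equilibration, or Mitsunobu inversion of the kinetic axial alcohol).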